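**Plan**

1. Retrosynthesis: cut the C10 ester first (core alcohol plus acid fragment 2, made by a Z-selective Wittig reaction), then the bond C6–C7 (bicyclo[3.2.1]octene back to a spiro[4.5]decadiene), then the spiro bond C1–C2 of the cyclopentane. That returns the whole core to one tert-butyl 3-methoxybenzoate with a single side chain.
2. Enabling feature: in the six-membered ring C1–C10–C9–C8–C7–C11 the carboxyl carbon is on C8, para to the spiro carbon C1, and the oxygen is on C10, ortho to it. This is the pattern of a 4-alkyl-3-methoxybenzoate, so a radical on C2 can attack the ipso carbon C1. The dearomatised ring then appears as an ester dienolate (C8), an enol ether (latent C10 ketone) and, after conjugation, an acceptor at C7.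
3. Forward order: side chain on the arene (Wittig, Sharpless epoxidation, cuprate opening), then the cyclopentane by dearomative radical spirocyclization, then the bicyclo[3.2.1]octene by a second epoxide-radical closure C6 to C7, then enone, reduction, esterification with fragment 2, oxidation of C12 and acid deprotection.
4. Stereochemistry: C5 comes from the Sharpless epoxidation and an invertive epoxide opening. C1 and C2 are relayed from C5 in the key step by allylic strain against the ortho methoxy group. C6 and C7 are relayed in the second closure, C10 by hydride delivery from the face of the one-carbon bridge, and the Z-alkene by a salt-free Wittig reaction.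

Key step: step 8

Locants used throughout, also for intermediates: C1 spiro/bridgehead carbon; C2 the carbon bearing the formyl carbon C12; C3 and C4 ring CH2; C5 ring-fusion CH; C6 the carbon bearing CH3 and C13 (CH2OH); C7 bridgehead CH; C8 the carboxyl-bearing alkene carbon; C9 alkene CH; C10 the acyloxy carbon; C11 the bridging CH2.

Assumption: 4-formyl-3-methoxybenzoic acid (1) is taken as purchasable, like its methyl ester; 3, 7, 19 and 22 are catalogue compounds.

**Route**

Step 1
Reactants: 1 4-formyl-3-methoxybenzoic acid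
Product: 2 tert-butyl 4-formyl-3-methoxybenzoate
Conditions: tert-butyl 2,2,2-trichloroacetimidate, BF3·OEt2 (cat.), CH2Cl2/cyclohexane, rt
Reagents that add atoms: tert-butyl 2,2,2-trichloroacetimidate, CC(C)(C)OC(=N)C(Cl)(Cl)Cl
Why: Acid-catalysed imidate esterification tert-butylates the carboxylic acid without touching the aldehyde and installs the ester that acid removes in the last step.

Step 2
Reactants: 2 tert-butyl 4-formyl-3-methoxybenzoate; 3 2-(triphenylphosphoranylidene)propanal
Product: 4 tert-butyl 3-methoxy-4-[(1E)-2-methyl-3-oxoprop-1-enyl]benzoate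
Conditions: toluene, 90 °C
Reagents that add atoms: none
Why: Wittig olefination with a stabilised formyl ylide should give the E-trisubstituted enal, with aryl and formyl groups trans.

Step 3
Reactants: 4 tert-butyl 3-methoxy-4-[(1E)-2-methyl-3-oxoprop-1-enyl]benzoate
Product: 5 tert-butyl 4-[(1E)-3-hydroxy-2-methylprop-1-enyl]-3-methoxybenzoate
Conditions: NaBH4, CeCl3·7H2O, MeOH, 0 °C
Reagents that add atoms: none
Why: Luche 1,2-reduction of the enal gives the allylic alcohol and leaves the aryl tert-butyl ester alone.

Step 4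
Reactants: 5 tert-butyl 4-[(1E)-3-hydroxy-2-methylprop-1-enyl]-3-methoxybenzoate
Product: 6 tert-butyl 4-[(2S,3S)-3-(hydroxymethyl)-3-methyloxiran-2-yl]-3-methoxybenzoate
Conditions: Ti(OiPr)4 (cat.), diethyl L-(+)-tartrate (cat.), tBuOOH, 4 Å molecular sieves, CH2Cl2, −20 °C
Reagents that add atoms: tert-butyl hydroperoxide, CC(C)(C)OO
Why: Sharpless asymmetric epoxidation of an E-trisubstituted allylic alcohol; with the L-(+)-tartrate the oxygen should arrive on the face that gives the (2S,3S)-epoxide, by analogy with E-cinnamyl-type alcohols, which fixes the benzylic carbon (future C5).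

Step 5
Reactants: 6 tert-butyl 4-[(2S,3S)-3-(hydroxymethyl)-3-methyloxiran-2-yl]-3-methoxybenzoate; 7 but-3-enylmagnesium bromide
Product: 8 tert-butyl 4-[(2R,3R)-1,2-dihydroxy-2-methylhept-6-en-3-yl]-3-methoxybenzoate
Conditions: 7 (3 equiv), CuI (10 mol%), THF, −40 → −10 °C; NH4Cl(aq)
Reagents that add atoms: none
Why: Copper-catalysed Grignard opening of the aryl epoxy alcohol by SN2 attack at the benzylic carbon (the other epoxide carbon is fully substituted) proceeds with inversion and sets C5 in its final configuration.

Step 6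
Reactants: 8 tert-butyl 4-[(2R,3R)-1,2-dihydroxy-2-methylhept-6-en-3-yl]-3-methoxybenzoate
Product: 9 tert-butyl 4-[(2R,3R)-2-hydroxy-2-methyl-1-(tosyloxy)hept-6-en-3-yl]-3-methoxybenzoate
Conditions: TsCl, Et3N, Bu2SnO (cat.), CH2Cl2, 0 °C → rt
Reagents that add atoms: p-toluenesulfonyl chloride, Cc1ccc(cc1)S(=O)(=O)Cl
Why: Tin-catalysed sulfonylation of a 1,2-diol takes the primary hydroxyl only and stores the second epoxide in a latent form that the titanium chemistry of step 8 does not touch.

Step 7
Reactants: 9 tert-butyl 4-[(2R,3R)-2-hydroxy-2-methyl-1-(tosyloxy)hept-6-en-3-yl]-3-methoxybenzoate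
Product: 10 tert-butyl 4-[(2R,3R)-2-hydroxy-2-methyl-5-(oxiran-2-yl)-1-(tosyloxy)pentan-3-yl]-3-methoxybenzoate (both oxirane epimers)
Conditions: mCPBA, NaHCO3, CH2Cl2, 0 °C
Reagents that add atoms: 3-chloroperoxybenzoic acid, OOC(=O)c1cccc(Cl)c1
Why: Prilezhaev epoxidation of the only alkene (the arene is electron-poor); the epimers at the oxirane carbon are irrelevant because that carbon becomes a planar radical.

Step 8
Reactants: 10 tert-butyl 4-[(2R,3R)-2-hydroxy-2-methyl-5-(oxiran-2-yl)-1-(tosyloxy)pentan-3-yl]-3-methoxybenzoate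
Product: 11 spiro[4.5]decadiene hydroxy tosylate (C2–CH2OH and the C5 side chain cis, both on the side of C11; C8 epimers)
Conditions: Cp2TiCl2 (2.5 equiv), Mn dust, THF, rt (forms Cp2TiCl); slow addition of 10; 2,4,6-collidine·HCl, rt
Reagents that add atoms: none
Why: Proposed new method: Cp2TiCl opens the terminal epoxide homolytically to the secondary β-titanoxy radical at C2, which attacks the arene ipso carbon C1 (para to the ester) in a 5-exo mode and so closes the cyclopentane C1–C2–C3–C4–C5; the spirocyclohexadienyl radical carries its spin on C8 next to the ester and is reduced by a second Cp2TiCl to a titanium ester dienolate that collidinium chloride protonates at C8 (a mixture there, erased in step 9). The closest known reaction types are the Cp2TiCl epoxide-opening Giese cyclization onto unsaturated esters, the titanocene-catalysed radical arylation of epoxides, and the SmI2 ketyl ipso-spirocyclization onto arenes that carry a para alkoxycarbonyl group. C1 is controlled by allylic strain: the benzylic hydrogen on C5 eclipses the ortho methoxy group, so the C4 tether reaches C1 from the face that leaves the bulky C6 carbinol on the side of C11–H. C2 is controlled in the same way: the CH2O–Ti group turns away from the methoxy-bearing C10 and ends cis to the C5 substituent (1,3-cis on the cyclopentane), the configuration of the target. The step needs ipso attack and reductive trapping to win over ortho attack, 1,4-aryl shift and reduction of the C2 radical; the para ester makes the ipso adduct a stabilised radical that trivalent titanium should reduce quickly, the ortho adducts lack this stabilisation, and secondary β-titanoxy radicals are reduced only slowly by Cp2TiCl.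

Step 9
Reactants: 11 spiro[4.5]decadiene hydroxy tosylate
Product: 13 triethylsilyl ether of the spiro epoxy 1,3-dienoate, via epoxy alcohol 12 (not isolated)
Conditions: K2CO3, MeOH, rt; concentrate; then Et3SiCl, imidazole, DMF, 0 °C
Reagents that add atoms: chlorotriethylsilane, CC[Si](Cl)(CC)CC
Why: Carbonate in methanol closes the 2,2-disubstituted epoxide by intramolecular Williamson displacement of the tosylate and equilibrates the skipped diene ester to the conjugated C7=C8–C9=C10(OMe) isomer (thermodynamic control, C8 stereocentre erased); the primary C12 hydroxyl is then silylated.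

Step 10
Reactants: 13 triethylsilyl ether of the spiro epoxy 1,3-dienoate
Product: 14 tricyclic alcohol (C6–C7 bond formed; C6 with CH3 exo and CH2OH endo; enol ether C9=C10; C8 epimers)
Conditions: Cp2TiCl2 (2.5 equiv), Mn dust, 2,4,6-collidine·HCl, THF, rt
Reagents that add atoms: none
Why: Known Cp2TiCl epoxide-opening Giese cyclization: the tertiary radical at C6 adds 5-exo to C7, the β-carbon of the dienoate, which forces the new bridge cis at C7; at C6 the CH2O–Ti arm should take the endo position beside C5–H (it avoids eclipsing C4 and can bind the C8 ester carbonyl) and leave methyl exo, and the resulting allyl/ester radical is reduced and protonated at C8.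

Step 11
Reactants: 14 tricyclic alcohol
Product: 15 tricyclic C13 tert-butyldimethylsilyl ether
Conditions: TBSCl, imidazole, DMAP (cat.), DMF, 40 °C
Reagents that add atoms: tert-butyldimethylsilyl chloride, CC(C)(C)[Si](C)(C)Cl
Why: Standard silylation of the neopentyl primary alcohol under non-acidic conditions that spare the enol ether.

Step 12
Reactants: 15 tricyclic C13 tert-butyldimethylsilyl ether
Product: 17 tricyclic enone ester (C10 ketone, C8=C9), via bromo ketone 16 (not isolated)
Conditions: NBS, NaHCO3, THF/H2O, 0 °C; work-up; then DBU, CH2Cl2, 0 °C → rt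
Reagents that add atoms: N-bromosuccinimide, O=C1CCC(=O)N1Br (bromine only in 16); water, O
Why: Bromination of the enol ether at its β-carbon C9 with capture by water gives the α-bromo ketone, and E1cB loss of HBr through the C8 ester enolate gives the C8=C9 ene-one ester; C1 is quaternary, so no other direction is open.

Step 13
Reactants: 17 tricyclic enone ester
Product: 18 tricyclic (10S)-allylic alcohol (hydroxyl on the face of the two-carbon bridge, anti to C11 and to C12)
Conditions: NaBH4, CeCl3·7H2O, MeOH/THF, −78 °C
Reagents that add atoms: none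
Why: Luche 1,2-reduction; hydride should attack C10 from the face of the one-carbon bridge C11, anti to the C1–C5 bond (Felkin-type, as in exo attack on bridged bicyclic ketones), which places the oxygen as in the target.

Step 14
Reactants: 19 7-bromoheptan-1-ol
Product: 20 (7-bromoheptyloxy)(tert-butyl)dimethylsilane
Conditions: TBSCl, imidazole, CH2Cl2, rt
Reagents that add atoms: tert-butyldimethylsilyl chloride, CC(C)(C)[Si](C)(C)Cl
Why: Standard silyl protection of the primary alcohol.

Step 15
Reactants: 20 (7-bromoheptyloxy)(tert-butyl)dimethylsilane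
Product: 21 [7-(tert-butyldimethylsilyloxy)heptyl]triphenylphosphonium bromide
Conditions: PPh3, MeCN, reflux
Reagents that add atoms: triphenylphosphine, c1ccc(cc1)P(c1ccccc1)c1ccccc1
Why: SN2 quaternisation of the phosphine by the primary bromide.

Step 16
Reactants: 21 [7-(tert-butyldimethylsilyloxy)heptyl]triphenylphosphonium bromide; 22 methyl 9-oxononanoate
Product: 24 methyl (9Z)-16-(tert-butyldimethylsilyloxy)hexadec-9-enoate, via phosphorus ylide 23 (not isolated)
Conditions: NaN(SiMe3)2, THF, −78 °C; then 22, −78 °C → rt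
Reagents that add atoms: none
Why: Wittig reaction of a non-stabilised ylide under lithium-free conditions should give the Z-alkene through the kinetically favoured cis-oxaphosphetane.

Step 17
Reactants: 24 methyl (9Z)-16-(tert-butyldimethylsilyloxy)hexadec-9-enoate
Product: 25 (9Z)-16-(tert-butyldimethylsilyloxy)hexadec-9-enoic acid
Conditions: LiOH, THF/MeOH/H2O, rt; then aq. HCl to pH 4
Reagents that add atoms: lithium hydroxide, [Li+].[OH-]
Why: Saponification of the methyl ester leaves the silyl ether and the Z-alkene untouched.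

Step 18
Reactants: 25 (9Z)-16-(tert-butyldimethylsilyloxy)hexadec-9-enoic acid; 18 tricyclic (10S)-allylic alcohol
Product: 27 fully protected C10 ester, via mixed anhydride 26 (not isolated)
Conditions: 25, 2,4,6-trichlorobenzoyl chloride, Et3N, THF, rt; then 18, DMAP, toluene, 60 °C
Reagents that add atoms: 2,4,6-trichlorobenzoyl chloride, O=C(Cl)c1c(Cl)cc(Cl)cc1Cl (aroyl group only in 26)
Why: Yamaguchi esterification acylates the hindered secondary alcohol with retention at C10 while all other hydroxyls are silylated.

Step 19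
Reactants: 27 fully protected C10 ester
Product: 28 C12 primary alcohol (both TBS ethers and the tert-butyl ester kept)
Conditions: PPTS (cat.), MeOH/CH2Cl2, 0 °C
Reagents that add atoms: none
Why: Acid-catalysed methanolysis cleaves a primary triethylsilyl ether much faster than primary TBS ethers.

Step 20
Reactants: 28 C12 primary alcohol
Product: 29 C12 aldehyde
Conditions: Dess–Martin periodinane, NaHCO3, CH2Cl2, 0 °C → rt
Reagents that add atoms: none
Why: Dess–Martin oxidation under buffered, non-basic conditions should give the aldehyde without epimerising the adjacent stereocentre C2.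

Step 21
Reactants: 29 C12 aldehyde
Product: 30 target CNP0148862.2
Conditions: CF3CO2H/CH2Cl2 (1:3), H2O (5 equiv), 0 °C → rt; then brief NaHCO3(aq)/THF work-up
Reagents that add atoms: none
Why: Acidolysis removes the tert-butyl ester (as isobutene) and both TBS ethers in one operation; the C10 allylic ester should resist ionisation because its cation would be conjugated with the carboxyl group.

**Compound list**

1 | 4-formyl-3-methoxybenzoic acid | COc1cc(C(=O)O)ccc1C=O | starting material
2 | tert-butyl 4-formyl-3-methoxybenzoate | COc1cc(C(=O)OC(C)(C)C)ccc1C=O | intermediate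
3 | 2-(triphenylphosphoranylidene)propanal | CC(C=O)=P(c1ccccc1)(c1ccccc1)c1ccccc1 | starting material
4 | tert-butyl 3-methoxy-4-[(1E)-2-methyl-3-oxoprop-1-enyl]benzoate | C/C(C=O)=C\c1ccc(C(=O)OC(C)(C)C)cc1OC | intermediate
5 | tert-butyl 4-[(1E)-3-hydroxy-2-methylprop-1-enyl]-3-methoxybenzoate | C/C(CO)=C\c1ccc(C(=O)OC(C)(C)C)cc1OC | intermediate
6 | tert-butyl 4-[(2S,3S)-3-(hydroxymethyl)-3-methyloxiran-2-yl]-3-methoxybenzoate | OC[C@]1(C)O[C@H]1c1ccc(C(=O)OC(C)(C)C)cc1OC | intermediate
7 | but-3-enylmagnesium bromide | C=CCC[Mg]Br | starting material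
8 | tert-butyl 4-[(2R,3R)-1,2-dihydroxy-2-methylhept-6-en-3-yl]-3-methoxybenzoate | C=CCC[C@H](c1ccc(C(=O)OC(C)(C)C)cc1OC)[C@@](C)(O)CO | intermediate
9 | tert-butyl 4-[(2R,3R)-2-hydroxy-2-methyl-1-(tosyloxy)hept-6-en-3-yl]-3-methoxybenzoate | C=CCC[C@H](c1ccc(C(=O)OC(C)(C)C)cc1OC)[C@@](C)(O)COS(=O)(=O)c1ccc(C)cc1 | intermediate
10 | tert-butyl 4-[(2R,3R)-2-hydroxy-2-methyl-5-(oxiran-2-yl)-1-(tosyloxy)pentan-3-yl]-3-methoxybenzoate, both oxirane epimers | C1OC1CC[C@H](c1ccc(C(=O)OC(C)(C)C)cc1OC)[C@@](C)(O)COS(=O)(=O)c1ccc(C)cc1 | intermediate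
11 | spiro diene: cyclopentane C1–C5 spiro at C1 to the 2,5-cyclohexadiene C1–C10(OMe)=C9–C8H(CO2tBu)–C7=C11; C2 bears CH2OH, C5 bears C6(OH)(CH3)CH2OTs; the two substituents cis and both on the side of C11; C8 epimers | C[C@](O)(COS(=O)(=O)c3ccc(C)cc3)[C@@H]1CC[C@H](CO)[C@]12C=CC(C(=O)OC(C)(C)C)C=C2OC | intermediate
12 | epoxy alcohol: as 11 but C6/C13 closed to the 2-methyloxirane and the ring conjugated to C7=C8(CO2tBu)–C9=C10(OMe), C11 now CH2 | C[C@]3(CO3)[C@@H]1CC[C@H](CO)[C@]12CC=C(C(=O)OC(C)(C)C)C=C2OC | intermediate
13 | C12 triethylsilyl ether of 12 | C[C@]3(CO3)[C@@H]1CC[C@H](CO[Si](CC)(CC)CC)[C@]12CC=C(C(=O)OC(C)(C)C)C=C2OC | intermediate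
14 | tricyclic alcohol: bicyclo[3.2.1]octene fused to the cyclopentane; C6 with CH3 exo (syn to C11) and CH2OH endo; C7–H bridgehead; enol ether C9=C10(OMe); C8H(CO2tBu) epimers; C12 OSiEt3 | C[C@@]1(CO)[C@H]2C[C@@]3(C(OC)=CC2C(=O)OC(C)(C)C)[C@@H](CO[Si](CC)(CC)CC)CC[C@@H]13 | intermediate
15 | C13 tert-butyldimethylsilyl ether of 14 | C[C@@]1(CO[Si](C)(C)C(C)(C)C)[C@H]2C[C@@]3(C(OC)=CC2C(=O)OC(C)(C)C)[C@@H](CO[Si](CC)(CC)CC)CC[C@@H]13 | intermediate
16 | 9-bromo-10-ketone from 15 (C8 and C9 epimers) | C[C@@]1(CO[Si](C)(C)C(C)(C)C)[C@H]2C[C@@]3(C(=O)C(Br)C2C(=O)OC(C)(C)C)[C@@H](CO[Si](CC)(CC)CC)CC[C@@H]13 | intermediate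
17 | tricyclic enone ester: C10 ketone, C8=C9, tert-butyl ester on C8 | C[C@@]1(CO[Si](C)(C)C(C)(C)C)[C@H]2C[C@@]3(C(=O)C=C2C(=O)OC(C)(C)C)[C@@H](CO[Si](CC)(CC)CC)CC[C@@H]13 | intermediate
18 | (10S)-allylic alcohol from 17, hydroxyl anti to C11 | C[C@@]1(CO[Si](C)(C)C(C)(C)C)[C@H]2C[C@@]3([C@@H](O)C=C2C(=O)OC(C)(C)C)[C@@H](CO[Si](CC)(CC)CC)CC[C@@H]13 | intermediate
19 | 7-bromoheptan-1-ol | OCCCCCCCBr | starting material
20 | (7-bromoheptyloxy)(tert-butyl)dimethylsilane | CC(C)(C)[Si](C)(C)OCCCCCCCBr | intermediate
21 | [7-(tert-butyldimethylsilyloxy)heptyl]triphenylphosphonium bromide | CC(C)(C)[Si](C)(C)OCCCCCCC[P+](c1ccccc1)(c1ccccc1)c1ccccc1.[Br-] | intermediate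
22 | methyl 9-oxononanoate | COC(=O)CCCCCCCC=O | starting material
23 | [7-(tert-butyldimethylsilyloxy)heptylidene]triphenylphosphorane | CC(C)(C)[Si](C)(C)OCCCCCCC=P(c1ccccc1)(c1ccccc1)c1ccccc1 | intermediate
24 | methyl (9Z)-16-(tert-butyldimethylsilyloxy)hexadec-9-enoate | COC(=O)CCCCCCC/C=C\CCCCCCO[Si](C)(C)C(C)(C)C | intermediate
25 | (9Z)-16-(tert-butyldimethylsilyloxy)hexadec-9-enoic acid | OC(=O)CCCCCCC/C=C\CCCCCCO[Si](C)(C)C(C)(C)C | intermediate
26 | mixed anhydride of 25 with 2,4,6-trichlorobenzoic acid | O=C(CCCCCCC/C=C\CCCCCCO[Si](C)(C)C(C)(C)C)OC(=O)c1c(Cl)cc(Cl)cc1Cl | intermediate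
27 | C10 ester of 18 with 25 (C12 OSiEt3, C13 OTBS, chain OTBS, tert-butyl ester) | C[C@@]1(CO[Si](C)(C)C(C)(C)C)[C@H]2C[C@@]3([C@@H](OC(=O)CCCCCCC/C=C\CCCCCCO[Si](C)(C)C(C)(C)C)C=C2C(=O)OC(C)(C)C)[C@@H](CO[Si](CC)(CC)CC)CC[C@@H]13 | intermediate
28 | C12 primary alcohol from 27 | C[C@@]1(CO[Si](C)(C)C(C)(C)C)[C@H]2C[C@@]3([C@@H](OC(=O)CCCCCCC/C=C\CCCCCCO[Si](C)(C)C(C)(C)C)C=C2C(=O)OC(C)(C)C)[C@@H](CO)CC[C@@H]13 | intermediate
29 | C12 aldehyde from 28 | C[C@@]1(CO[Si](C)(C)C(C)(C)C)[C@H]2C[C@@]3([C@@H](OC(=O)CCCCCCC/C=C\CCCCCCO[Si](C)(C)C(C)(C)C)C=C2C(=O)OC(C)(C)C)[C@@H](C=O)CC[C@@H]13 | intermediate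
30 | CNP0148862.2 | C[C@@]1(CO)[C@H]2C[C@@]3([C@@H](OC(=O)CCCCCCC/C=C\CCCCCCO)C=C2C(=O)O)[C@@H](C=O)CC[C@@H]13 | target

**Step count and risks**

Total: 21 steps. Longest linear sequence: 17 steps (steps 1–13 and 18–21); fragment 2 takes 4 steps (14–17).

Steps most likely to fail:

1. Step 8 (the proposed new method). The C2 radical may be reduced to an organotitanium and eliminate back to the alkene, may attack an ortho carbon, or the spiro radical may reopen by 1,4-aryl shift before it is reduced.

2. Step 10. A second Cp2TiCl may intercept the tertiary radical (β-hydride elimination or deoxygenation) before it closes, and the two arms at C6 may be poorly differentiated. Fallback, setting out from 13: the epoxide is isomerised with diethylaluminium 2,2,6,6-tetramethylpiperidide (toluene, 0 °C) to the 2-methylene alcohol F1, which is also what the elimination side reaction would give. Fe(acac)3 and PhSiH3 in EtOH at 60 °C then generate the same tertiary C6 radical by hydrogen-atom transfer to the 1,1-disubstituted alkene, with no stoichiometric reductant to trap it, and the free hydroxyl can hydrogen-bond to the C8 ester during the 5-exo Giese closure. The sequence comes back at 14.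

3. Step 13. Hydride may be delivered from the face of the two-carbon bridge, because the C12 silyloxymethyl group sits 1,3-syn to the intended trajectory, giving poor facial selectivity at C10. Fallback, setting out from 17: Meerwein–Ponndorf–Verley reduction (Al(OiPr)3, iPrOH, toluene, 80 °C) under reversible hydride transfer replaces kinetic by thermodynamic control. The C10-epimeric alcohol F2 has its oxygen 1,3-syn to C12 and should drain through 17 into the less strained epimer. The sequence comes back at 18.

Further compounds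
F1 | step 10 | 2-methylene alcohol (C5 bears C(=CH2)CH2OH; otherwise as 13) | C=C(CO)[C@@H]1CC[C@H](CO[Si](CC)(CC)CC)[C@]12CC=C(C(=O)OC(C)(C)C)C=C2OC
F2 | step 13 | (10R)-epimer of 18 | C[C@@]1(CO[Si](C)(C)C(C)(C)C)[C@H]2C[C@@]3([C@H](O)C=C2C(=O)OC(C)(C)C)[C@@H](CO[Si](CC)(CC)CC)CC[C@@H]13
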